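**Plan**

- Retrosynthesis: the phenol is taken back to its keto tautomer and then, by returning benzenesulfenic acid across C4a=C8a, to a 4a‑sulfinyl enedione. Ring A is cut at C8–C8a and C4a–C5 in one [4+2] disconnection, then the C4a–S bond, then C2–C3 and O1–C8a of ring C (hetero‑Diels–Alder), and the prenyl–CH2 bond of the diene.
- Enabling feature: ring C with C2 is a 2‑aryl‑2,3‑dihydropyran‑4‑one whose enol ether double bond is C4a=C8a, shared with ring A. The other ring A atoms, C5–C8 with O7 and the C8 prenyl chain, are the skeleton of a 4‑prenyl 1‑amino‑3‑silyloxybutadiene.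
- Forward order: ring C is built on the chroman aldehyde, C4a is sulfenylated and oxidised, ring A is closed by cycloaddition with loss of the amine, and sulfenic acid is eliminated last to give the arene.
- Stereochemistry: C2 is the only stereocentre. It is set S in step 1 by the chiral titanium catalyst and then meets only neutral or mildly acidic conditions; sulfur and the transient centres C4a, C5, C8 and C8a are erased.
- Design choice: a dimethylamino donor is used on the diene, not a methoxy donor, so that the cycloaddition runs cold and the C5 leaving group is removed before the sulfoxide is heated.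

Key step: step 6

Assumption: the (S)‑BINOL titanium catalyst is taken to direct the diene to the Si face of the aryl aldehyde, which gives S at C2; the sense is checked on 4 and the ligand antipode is used if it proves opposite.

**Step 1**
Reactants: 1 2,2‑dimethylchroman‑6‑carbaldehyde; 2 (E)‑1‑methoxy‑3‑(trimethylsilyloxy)buta‑1,3‑diene
Product: 4 (S)‑2‑(2,2‑dimethylchroman‑6‑yl)‑2,3‑dihydro‑4H‑pyran‑4‑one, via silyl aldol adduct 3 (not isolated)
Conditions: (S)‑BINOL (20 mol %), Ti(OiPr)4 (10 mol %), CF3CO2H (cat.), 4 Å MS, Et2O, −20 °C; then CF3CO2H, CH2Cl2, 0 °C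
Reagents that add atoms: none
Why: A titanium BINOL catalysed Mukaiyama aldol addition of the siloxydiene, followed by acid‑mediated oxa‑Michael closure with loss of methanol (formal hetero‑Diels–Alder reaction), is established for aryl aldehydes; the catalyst directs the diene to the Si face of the formyl group and so sets C2 as S.

**Step 2**
Reactants: 4 (S)‑2‑(2,2‑dimethylchroman‑6‑yl)‑2,3‑dihydro‑4H‑pyran‑4‑one
Product: 6 (S)‑2‑(2,2‑dimethylchroman‑6‑yl)‑5‑(phenylthio)‑2,3‑dihydro‑4H‑pyran‑4‑one, via chloro sulfide adduct 5 (not isolated)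
Conditions: PhSH, N‑chlorosuccinimide, CH2Cl2, 0 °C; add 4, −78 → 0 °C; Et3N, 0 °C → rt
Reagents that add atoms: thiophenol, Sc1ccccc1 (chlorinated in the flask by N‑chlorosuccinimide to benzenesulfenyl chloride, ClSc1ccccc1)
Why: Electrophilic sulfenylation: the enol ether carbon C5 of the vinylogous ester should add the sulfenyl chloride, and triethylamine then removes HCl across C5–C6 to restore the push–pull alkene, leaving C2 untouched.

**Step 3**
Reactants: 6 (S)‑2‑(2,2‑dimethylchroman‑6‑yl)‑5‑(phenylthio)‑2,3‑dihydro‑4H‑pyran‑4‑one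
Product: 7 (2S)‑2‑(2,2‑dimethylchroman‑6‑yl)‑5‑(phenylsulfinyl)‑2,3‑dihydro‑4H‑pyran‑4‑one (both sulfur epimers)
Conditions: mCPBA (1.0 equiv), CH2Cl2, −78 → −40 °C
Reagents that add atoms: mCPBA (3‑chloroperoxybenzoic acid), OOC(=O)c1cccc(Cl)c1
Why: Sulfide to sulfoxide oxidation with one equivalent of peracid at low temperature should be faster than attack on the electron‑poor alkene or further oxidation to the sulfone; the sulfur configuration is irrelevant because sulfur is lost later.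

**Step 4**
Reactants: 8 (E)‑4‑(dimethylamino)but‑3‑en‑2‑one; 9 prenyl bromide
Product: 11 (E)‑1‑(dimethylamino)‑7‑methylocta‑1,6‑dien‑3‑one, via lithium enolate 10 (not isolated)
Conditions: LiN(iPr)2, THF, −78 °C; 9, −78 → 0 °C
Reagents that add atoms: none
Why: Kinetic deprotonation of the vinylogous amide at its methyl group, the only enolisable site, and SN2 alkylation of the cross‑conjugated enolate by the allylic bromide (enolate alkylation).

**Step 5**
Reactants: 11 (E)‑1‑(dimethylamino)‑7‑methylocta‑1,6‑dien‑3‑one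
Product: 13 (1E,3Z)‑3‑(tert‑butyldimethylsilyloxy)‑N,N,7‑trimethylocta‑1,3,6‑trien‑1‑amine, via potassium enolate 12 (not isolated)
Conditions: KN(SiMe3)2, THF, −78 °C; tBuMe2SiCl, −78 °C → rt
Reagents that add atoms: tert‑butyldimethylsilyl chloride, CC(C)(C)[Si](C)(C)Cl
Why: O‑silylation of the potassium enolate (silyl enol ether formation, as used for 1‑amino‑3‑silyloxy dienes); the chain should lie trans to the aminovinyl group (3Z), so that it points outward in the s‑cis diene.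

**Step 6**
Reactants: 7 (2S)‑2‑(2,2‑dimethylchroman‑6‑yl)‑5‑(phenylsulfinyl)‑2,3‑dihydro‑4H‑pyran‑4‑one; 13 (1E,3Z)‑3‑(tert‑butyldimethylsilyloxy)‑N,N,7‑trimethylocta‑1,3,6‑trien‑1‑amine
Product: 15 (2S)‑2‑(2,2‑dimethylchroman‑6‑yl)‑8‑(3‑methylbut‑2‑enyl)‑4a‑(phenylsulfinyl)‑2,3,8,8a‑tetrahydro‑4H‑chromene‑4,7(4aH)‑dione (cis‑fused diastereomer mixture), via amino cycloadduct 14 (not isolated)
Conditions: 13 (2 equiv), PhMe, −20 → 20 °C; then 1 M HCl, THF, 0 °C
Reagents that add atoms: none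
Why: Proposed new method: the silyl enol ether terminus of 13 (C8, carrying the prenyl chain) is its most nucleophilic carbon and should bond to C8a of 7, which is β to both the ketone and the sulfinyl group, while the amino‑bearing terminus (C5) bonds to C4a in an asynchronous [4+2] cycloaddition; cold dilute acid then hydrolyses the silyl enol ether of 14 and expels dimethylamine from the position β to the new C7 ketone, giving enone 15. The closest known reactions are Diels–Alder reactions of 2‑sulfinyl enones, sulfinylquinones and 3‑activated chromones with 1‑hetero‑3‑silyloxy dienes and the cyclohexenone synthesis from 1‑amino‑3‑silyloxy dienes, but a 5‑sulfinyl‑2,3‑dihydropyran‑4‑one has not been shown as the dienophile. Ring A closes as a six‑membered carbocycle by intermolecular [4+2] cycloaddition across the C4a=C8a enol ether bond. The new centres at C4a, C8 and C8a (and C5 in 14) need no control because all are erased on aromatisation, the suprafacial addition alone ensures that sulfur and H‑8a are cis, and C2 is untouched by the neutral and then mildly acidic medium. The selectivities required are the regiochemistry, secured by the polarity match just described, and the order of the two eliminations: an amino diene is used because it should react well below the temperature at which the sulfoxide eliminates and offsets the donor effect of O1, so that the C5 leaving group is gone (C5 becomes sp2) before sulfenic acid can be lost toward the allylic H‑5, which would end in a 5‑amino dienone that cannot aromatise.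

**Step 7**
Reactants: 15 (2S)‑2‑(2,2‑dimethylchroman‑6‑yl)‑8‑(3‑methylbut‑2‑enyl)‑4a‑(phenylsulfinyl)‑2,3,8,8a‑tetrahydro‑4H‑chromene‑4,7(4aH)‑dione
Product: 17 euchrenone a17 [(S)‑2‑(2,2‑dimethylchroman‑6‑yl)‑7‑hydroxy‑8‑(3‑methylbut‑2‑enyl)chroman‑4‑one], via dienone tautomer 16 (not isolated)
Conditions: PhMe, 80 °C
Reagents that add atoms: none
Why: Thermal syn elimination of benzenesulfenic acid (sulfoxide pyrolysis): in 15 the only β‑hydrogen on an sp3 carbon is H‑8a, cis to sulfur, so C4a=C8a should form and the resulting cyclohexa‑2,4‑dienone should tautomerise to the phenol, while the neutral medium leaves C2 alone.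

**Compound list**

1 | 2,2‑dimethylchroman‑6‑carbaldehyde | O=Cc1ccc2c(c1)CCC(C)(C)O2 | starting material
2 | (E)‑1‑methoxy‑3‑(trimethylsilyloxy)buta‑1,3‑diene | CO/C=C/C(=C)O[Si](C)(C)C | starting material
3 | (S,E)‑5‑(2,2‑dimethylchroman‑6‑yl)‑1‑methoxy‑5‑(trimethylsilyloxy)pent‑1‑en‑3‑one (formed in the flask) | C[Si](C)(C)O[C@H](c1ccc2c(c1)CCC(C)(C)O2)CC(=O)/C=C/OC | intermediate
4 | (S)‑2‑(2,2‑dimethylchroman‑6‑yl)‑2,3‑dihydro‑4H‑pyran‑4‑one | O1[C@H](c2ccc3c(c2)CCC(C)(C)O3)CC(=O)C=C1 | intermediate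
5 | (2S)‑6‑chloro‑2‑(2,2‑dimethylchroman‑6‑yl)‑5‑(phenylthio)tetrahydro‑4H‑pyran‑4‑one, diastereomer mixture at C5 and C6 (formed in the flask) | O1[C@H](c2ccc3c(c2)CCC(C)(C)O3)CC(=O)C(Sc2ccccc2)C1Cl | intermediate
6 | (S)‑2‑(2,2‑dimethylchroman‑6‑yl)‑5‑(phenylthio)‑2,3‑dihydro‑4H‑pyran‑4‑one | O1[C@H](c2ccc3c(c2)CCC(C)(C)O3)CC(=O)C(Sc2ccccc2)=C1 | intermediate
7 | (2S)‑2‑(2,2‑dimethylchroman‑6‑yl)‑5‑(phenylsulfinyl)‑2,3‑dihydro‑4H‑pyran‑4‑one, both sulfur epimers | O1[C@H](c2ccc3c(c2)CCC(C)(C)O3)CC(=O)C(S(=O)c2ccccc2)=C1 | intermediate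
8 | (E)‑4‑(dimethylamino)but‑3‑en‑2‑one | CN(C)/C=C/C(C)=O | starting material
9 | prenyl bromide (1‑bromo‑3‑methylbut‑2‑ene) | CC(C)=CCBr | starting material
10 | lithium (E)‑4‑(dimethylamino)buta‑1,3‑dien‑2‑olate (formed in the flask) | [Li]OC(=C)/C=C/N(C)C | intermediate
11 | (E)‑1‑(dimethylamino)‑7‑methylocta‑1,6‑dien‑3‑one | CN(C)/C=C/C(=O)CCC=C(C)C | intermediate
12 | potassium (1E,3Z)‑1‑(dimethylamino)‑7‑methylocta‑1,3,6‑trien‑3‑olate (formed in the flask) | [K]OC(/C=C/N(C)C)=C\CC=C(C)C | intermediate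
13 | (1E,3Z)‑3‑(tert‑butyldimethylsilyloxy)‑N,N,7‑trimethylocta‑1,3,6‑trien‑1‑amine | CN(C)/C=C/C(O[Si](C)(C)C(C)(C)C)=C/CC=C(C)C | intermediate
14 | (2S)‑7‑(tert‑butyldimethylsilyloxy)‑5‑(dimethylamino)‑2‑(2,2‑dimethylchroman‑6‑yl)‑8‑(3‑methylbut‑2‑enyl)‑4a‑(phenylsulfinyl)‑2,3,4a,5,8,8a‑hexahydro‑4H‑chromen‑4‑one, cis‑fused diastereomer mixture (formed in the flask) | O1[C@H](c2ccc3c(c2)CCC(C)(C)O3)CC(=O)C2(S(=O)c3ccccc3)C(N(C)C)C=C(O[Si](C)(C)C(C)(C)C)C(CC=C(C)C)C12 | intermediate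
15 | (2S)‑2‑(2,2‑dimethylchroman‑6‑yl)‑8‑(3‑methylbut‑2‑enyl)‑4a‑(phenylsulfinyl)‑2,3,8,8a‑tetrahydro‑4H‑chromene‑4,7(4aH)‑dione, cis‑fused diastereomer mixture | O1[C@H](c2ccc3c(c2)CCC(C)(C)O3)CC(=O)C2(S(=O)c3ccccc3)C=CC(=O)C(CC=C(C)C)C12 | intermediate
16 | (S)‑2‑(2,2‑dimethylchroman‑6‑yl)‑8‑(3‑methylbut‑2‑enyl)‑2,3‑dihydro‑4H‑chromene‑4,7(8H)‑dione (formed in the flask) | O1[C@H](c2ccc3c(c2)CCC(C)(C)O3)CC(=O)C2=C1C(CC=C(C)C)C(=O)C=C2 | intermediate
17 | euchrenone a17, (S)‑2‑(2,2‑dimethylchroman‑6‑yl)‑7‑hydroxy‑8‑(3‑methylbut‑2‑enyl)chroman‑4‑one | CC(C)=CCc1c(O)ccc2c1O[C@H](c1ccc3c(c1)CCC(C)(C)O3)CC2=O | target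

**Count**

Total: 7 steps. Longest linear sequence: 5 steps (steps 1, 2, 3, 6, 7 from aldehyde 1); the diene arm is 2 steps (4, 5).

**Steps most likely to fail**

1. Step 6. The diene may add to C8a in a stepwise manner and expel O1 (ring opening of the vinylogous ester) instead of closing ring A, or sulfenic acid may be lost toward H‑5 before the amine is removed. The fallback uses known chemistry, sets out from aldehyde 1 and prenyl bromide 9, and returns at target 17. 2,4‑Dihydroxyacetophenone is C‑prenylated with 9 in aqueous KOH to 1‑[2,4‑dihydroxy‑3‑(3‑methylbut‑2‑enyl)phenyl]ethanone F1. Its 4‑hydroxyl is protected (MOMCl, iPr2NEt) as 1‑[2‑hydroxy‑4‑(methoxymethoxy)‑3‑(3‑methylbut‑2‑enyl)phenyl]ethanone F2. Claisen–Schmidt condensation with 1 (KOH, EtOH) should give (E)‑3‑(2,2‑dimethylchroman‑6‑yl)‑1‑[2‑hydroxy‑4‑(methoxymethoxy)‑3‑(3‑methylbut‑2‑enyl)phenyl]prop‑2‑en‑1‑one F3. NaOAc in refluxing EtOH closes it by oxa‑Michael addition to racemic 2‑(2,2‑dimethylchroman‑6‑yl)‑7‑(methoxymethoxy)‑8‑(3‑methylbut‑2‑enyl)chroman‑4‑one F4. Kinetic resolution by asymmetric transfer hydrogenation (RuCl[(R,R)‑TsDPEN](p‑cymene), HCO2H/Et3N) should leave (S)‑2‑(2,2‑dimethylchroman‑6‑yl)‑7‑(methoxymethoxy)‑8‑(3‑methylbut‑2‑enyl)chroman‑4‑one F5, while the R enantiomer is reduced to (2R,4R)‑2‑(2,2‑dimethylchroman‑6‑yl)‑7‑(methoxymethoxy)‑8‑(3‑methylbut‑2‑enyl)chroman‑4‑ol F6. HCl in MeOH then removes the methoxymethyl group from F5 to give 17.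

2. Step 4. Proton transfer between product and enolate may lead to double alkylation, and the enolate may condense with itself on warming. The fallback sets out from 9 and returns at 11. The lithium enolate of N‑methoxy‑N‑methylacetamide (LiN(iPr)2, THF, −78 °C) is alkylated with 9 to N‑methoxy‑N,5‑dimethylhex‑4‑enamide F8. HC≡CMgBr converts it into 7‑methyloct‑6‑en‑1‑yn‑3‑one F9. Conjugate addition of dimethylamine (THF, 0 °C) to the ynone should give the E enaminone 11.

3. Step 2. The sulfenyl chloride may attack the electron‑rich chroman ring, or the chloro sulfide may fail to lose HCl cleanly. The fallback sets out from 4 and returns at 6. α‑Iodination (I2, pyridine, CH2Cl2) gives (S)‑2‑(2,2‑dimethylchroman‑6‑yl)‑5‑iodo‑2,3‑dihydro‑4H‑pyran‑4‑one F7. A palladium‑catalysed C–S coupling with thiophenol (Pd2(dba)3, Xantphos, iPr2NEt, 1,4‑dioxane, 80 °C) should then give sulfide 6.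

**Further compounds**

F1 | step 6 | 1‑[2,4‑dihydroxy‑3‑(3‑methylbut‑2‑enyl)phenyl]ethanone | CC(=O)c1ccc(O)c(CC=C(C)C)c1O
F2 | step 6 | 1‑[2‑hydroxy‑4‑(methoxymethoxy)‑3‑(3‑methylbut‑2‑enyl)phenyl]ethanone | CC(=O)c1ccc(OCOC)c(CC=C(C)C)c1O
F3 | step 6 | (E)‑3‑(2,2‑dimethylchroman‑6‑yl)‑1‑[2‑hydroxy‑4‑(methoxymethoxy)‑3‑(3‑methylbut‑2‑enyl)phenyl]prop‑2‑en‑1‑one | COCOc1ccc(C(=O)/C=C/c2ccc3c(c2)CCC(C)(C)O3)c(O)c1CC=C(C)C
F4 | step 6 | racemic 2‑(2,2‑dimethylchroman‑6‑yl)‑7‑(methoxymethoxy)‑8‑(3‑methylbut‑2‑enyl)chroman‑4‑one | COCOc1ccc2c(c1CC=C(C)C)OC(c1ccc3c(c1)CCC(C)(C)O3)CC2=O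
F5 | step 6 | (S)‑2‑(2,2‑dimethylchroman‑6‑yl)‑7‑(methoxymethoxy)‑8‑(3‑methylbut‑2‑enyl)chroman‑4‑one | COCOc1ccc2c(c1CC=C(C)C)O[C@H](c1ccc3c(c1)CCC(C)(C)O3)CC2=O
F6 | step 6 | (2R,4R)‑2‑(2,2‑dimethylchroman‑6‑yl)‑7‑(methoxymethoxy)‑8‑(3‑methylbut‑2‑enyl)chroman‑4‑ol | COCOc1ccc2c(c1CC=C(C)C)O[C@@H](c1ccc3c(c1)CCC(C)(C)O3)C[C@H]2O
F7 | step 2 | (S)‑2‑(2,2‑dimethylchroman‑6‑yl)‑5‑iodo‑2,3‑dihydro‑4H‑pyran‑4‑one | O1[C@H](c2ccc3c(c2)CCC(C)(C)O3)CC(=O)C(I)=C1
F8 | step 4 | N‑methoxy‑N,5‑dimethylhex‑4‑enamide | CON(C)C(=O)CCC=C(C)C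
F9 | step 4 | 7‑methyloct‑6‑en‑1‑yn‑3‑one | C#CC(=O)CCC=C(C)C
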